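The route disconnects two C–C bonds at the furan: furan C3 to the tropone carbonyl carbon, and furan C4 to the carbon shared by the seven-membered ring and ring B (the one flanked by the C–OH carbon and the ring-B ketone). These two carbons become the termini of an ester-derived carbonyl ylide, and the furan C3–C4 bond an ynone triple bond. One rhodium-carbenoid operation then forms both C–C bonds and closes the oxygen-bridged seven-membered ring and ring B. The precursor is a 2-diazo-1,3-diaryl-1,3-dione: one aryl carries an ortho methyl ester, the other an ortho silyloxy-propargyl arm ending in the prenyl ynone. Reductive bridge opening and furan-forming cyclodehydration finish the achiral target.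

Key step: step 9

Remark on the chemistry: radermachol has no stereocentre. The silyloxy carbon, the secondary carbinol centres of 9, 10 and 14, and the bridgeheads of 17 are all destroyed later, so every chiral intermediate is carried as a racemate and, where it applies, as a diastereomer mixture. The diazo group is installed before the ynone exists, and the ynone is unveiled only in the step before the key step, so that no 1,3-diketone carbanion is ever exposed to the ynone (Michael closure) or to the ortho ester (Dieckmann closure).

Step 1
Reactants: 1 1-bromo-2-(diethoxymethyl)benzene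
Product: 3 2-(diethoxymethyl)benzaldehyde, via aryllithium 2 (not isolated)
Conditions: n-BuLi, THF, −78 °C; DMF, −78 °C → rt; H2O
Reagents that add atoms: N,N-dimethylformamide, CN(C)C=O
Why: Bromine–lithium exchange is fast at −78 °C and leaves the acetal untouched, so formylation of the aryllithium with DMF (halogen–metal exchange followed by Bouveault formylation) should give the mono-protected dialdehyde.

Step 2
Reactants: 3 2-(diethoxymethyl)benzaldehyde; 4 ethynylmagnesium bromide
Product: 5 1-[2-(diethoxymethyl)phenyl]prop-2-yn-1-ol (racemic)
Conditions: THF, 0 °C → rt; H2O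
Reagents that add atoms: none
Why: Grignard 1,2-addition to the only free aldehyde should give the propargylic alcohol, whose new carbinol centre is formed without control because it later becomes furan C5.

Step 3
Reactants: 5 1-[2-(diethoxymethyl)phenyl]prop-2-yn-1-ol
Product: 6 tert-butyl{1-[2-(diethoxymethyl)phenyl]prop-2-yn-1-yloxy}dimethylsilane (racemic)
Conditions: TBSCl, imidazole, DMAP (cat.), DMF, rt
Reagents that add atoms: tert-butyl(chloro)dimethylsilane (TBSCl), CC(C)(C)[Si](C)(C)Cl
Why: Imidazole-mediated silylation of the secondary alcohol (silyl ether formation) uses no silyl triflate or acid, so the diethyl acetal should survive.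

Step 4
Reactants: 6 tert-butyl{1-[2-(diethoxymethyl)phenyl]prop-2-yn-1-yloxy}dimethylsilane; 7 3-methylbut-2-enal
Product: 9 1-[tert-butyl(dimethyl)silyloxy]-1-[2-(diethoxymethyl)phenyl]-6-methylhept-5-en-2-yn-4-ol (racemic diastereomer mixture), via lithium acetylide 8 (not isolated)
Conditions: n-BuLi (1.0 equiv), THF, −78 °C; 7, −78 → −20 °C; H2O
Reagents that add atoms: none
Why: The terminal alkyne C–H is by far the most acidic site, so one equivalent of n-BuLi should give the acetylide, which adds 1,2 to the enal at low temperature (acetylide addition to an aldehyde); the new carbinol centre is uncontrolled and is oxidized in step 8.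

Step 5
Reactants: 9 1-[tert-butyl(dimethyl)silyloxy]-1-[2-(diethoxymethyl)phenyl]-6-methylhept-5-en-2-yn-4-ol
Product: 10 2-{1-[tert-butyl(dimethyl)silyloxy]-4-hydroxy-6-methylhept-5-en-2-yn-1-yl}benzaldehyde (racemic diastereomer mixture)
Conditions: PPTS (cat.), acetone/H2O, rt
Reagents that add atoms: water, O
Why: An aryl aldehyde diethyl acetal ionizes to a benzylic oxocarbenium ion under buffered acid far milder than that needed to ionize the allylic–propargylic alcohol or to cleave the silyl ether, so selective acetal hydrolysis is expected.

Step 6
Reactants: 11 2-(methoxycarbonyl)benzoic acid (monomethyl phthalate)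
Product: 13 methyl 2-(2-diazoacetyl)benzoate, via acid chloride 12 (not isolated)
Conditions: (COCl)2, DMF (cat.), CH2Cl2, 0 °C → rt; TMSCHN2, Et3N, THF/MeCN, 0 °C; H2O
Reagents that add atoms: (trimethylsilyl)diazomethane, C[Si](C)(C)C=[N+]=[N-]
Why: The half-ester should give its acid chloride below room temperature (which avoids the cyclic pseudo-chloride), and C-acylation of the silyl diazomethane with loss of silicon on aqueous work-up is the diazomethane-free form of the Arndt–Eistert diazoketone synthesis.

Step 7
Reactants: 10 2-{1-[tert-butyl(dimethyl)silyloxy]-4-hydroxy-6-methylhept-5-en-2-yn-1-yl}benzaldehyde; 13 methyl 2-(2-diazoacetyl)benzoate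
Product: 14 methyl 2-[3-(2-{1-[tert-butyl(dimethyl)silyloxy]-4-hydroxy-6-methylhept-5-en-2-yn-1-yl}phenyl)-2-diazo-3-hydroxypropanoyl]benzoate (racemic diastereomer mixture)
Conditions: DBU (0.2 equiv), MeCN, rt
Reagents that add atoms: none
Why: Catalytic DBU reversibly deprotonates the diazo carbon, and the carbanion adds to the non-enolizable aryl aldehyde (aldol-type addition of an acyldiazomethane) while its low concentration limits attack on the neighbouring ester; the new carbinol centre is uncontrolled and is oxidized in step 8.

Step 8
Reactants: 14 methyl 2-[3-(2-{1-[tert-butyl(dimethyl)silyloxy]-4-hydroxy-6-methylhept-5-en-2-yn-1-yl}phenyl)-2-diazo-3-hydroxypropanoyl]benzoate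
Product: 15 methyl 2-[3-(2-{1-[tert-butyl(dimethyl)silyloxy]-6-methyl-4-oxohept-5-en-2-yn-1-yl}phenyl)-2-diazo-3-oxopropanoyl]benzoate (racemic)
Conditions: IBX (3 equiv), DMSO, rt; used at once
Reagents that add atoms: none
Why: Neutral IBX in DMSO is an established oxidant for converting β-hydroxy-α-diazo carbonyl compounds into 2-diazo-1,3-dicarbonyls with the diazo group intact, and it should oxidize the allylic–propargylic alcohol to the ynone in the same operation (hypervalent-iodine alcohol oxidation).

Step 9
Reactants: 15 methyl 2-[3-(2-{1-[tert-butyl(dimethyl)silyloxy]-6-methyl-4-oxohept-5-en-2-yn-1-yl}phenyl)-2-diazo-3-oxopropanoyl]benzoate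
Product: 17 oxygen-bridged cycloadduct (racemic; both epimers at the silyloxy carbon), via carbonyl ylide 16 (not isolated)
Conditions: Rh2(OAc)4 (2 mol %), PhH, 80 °C, slow addition of 15
Reagents that add atoms: none
Why: Divalent rhodium in Rh2(OAc)4 releases N2 from 15 to give an electrophilic carbenoid between the two aryl ketones, the carbonyl oxygen of the ortho methyl ester closes onto it to form the 1-methoxy-2-benzopyrylium-4-olate 16, and this dipole adds across the tethered ynone in an intramolecular 1,3-dipolar cycloaddition. The closest known chemistry is the tandem rhodium-carbenoid cyclization–cycloaddition of ortho-alkoxycarbonyl aryl diazoketones with alkynes, which gives oxygen-bridged benzocycloheptenones, together with the trapping of carbonyl ylides by tethered alkynes; the combination of an ester-derived ylide with a dipolarophile tethered through the aroyl group is not itself precedented. The ylide ring (the later oxygen bridge) closes by O–C bond formation in a six-membered mode set up by the ortho geometry; ring B closes as a six-membered ring when the aroyl-bearing ylide carbon bonds to the alkyne carbon next to the silyloxy carbon through the four-atom tether; the seven-membered carbocycle closes when the methoxy-bearing ylide carbon bonds to the alkyne carbon that carries the enoyl group. Both bridgehead centres arise by suprafacial addition to one face of the planar dipole, so the bridge dictates their relative configuration; the product is racemic and both epimers at the silyloxy carbon are acceptable because all three centres are destroyed later. The step needs chemoselective capture of the carbenoid by the ester, which should hold because the ester is the only carbonyl within reach through a six-membered ring (the benzylic oxygen is a bulky silyl ether and not a ketone, and the ynone carbonyl is too far away), and a single regiochemistry, which the short tether enforces. The electron-poor ynone matches the electron-rich dipole and resists direct attack by the carbenoid, and slow addition of freshly made 15 to the hot catalyst should keep thermal addition of the diazo group to the ynone from competing.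

Step 10
Reactants: 17 oxygen-bridged cycloadduct
Product: 19 silyl-protected hydroxybenzotropone (racemic), via methyl hemiketal 18 (not isolated)
Conditions: SmI2 (2.2 equiv), THF/MeOH, −78 °C
Reagents that add atoms: none
Why: Electron transfer from divalent samarium to either ketone flanking the bridgehead should expel the α-oxygen (reductive cleavage of an α-alkoxy ketone), after which hemiketal 18 collapses to the tropone carbonyl with loss of methanol and the 1,3-diketone enolizes into the hydroxytropone, a cleavage expected to outrun dienone reduction at −78 °C.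

Step 11
Reactants: 19 silyl-protected hydroxybenzotropone
Product: 22 radermachol, via free alcohol 20 (not isolated), via cyclic hemiketal 21 (not isolated)
Conditions: aq HF, MeCN, 0 °C → rt
Reagents that add atoms: none
Why: Acidic fluoride removes the silyl group, and the freed benzylic alcohol, held cis to the enoyl carbonyl across the ring alkene, should add to it and lose water to give the aromatic furan (cyclodehydration of a cis-γ-hydroxy enone, a Paal–Knorr-type closure).

Compound list
1 | 1-bromo-2-(diethoxymethyl)benzene | CCOC(OCC)c1ccccc1Br | starting material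
2 | [2-(diethoxymethyl)phenyl]lithium (not isolated) | CCOC(OCC)c1ccccc1[Li] | intermediate
3 | 2-(diethoxymethyl)benzaldehyde | CCOC(OCC)c1ccccc1C=O | intermediate
4 | ethynylmagnesium bromide | C#C[Mg]Br | starting material
5 | 1-[2-(diethoxymethyl)phenyl]prop-2-yn-1-ol (racemic) | CCOC(OCC)c1ccccc1C(O)C#C | intermediate
6 | tert-butyl{1-[2-(diethoxymethyl)phenyl]prop-2-yn-1-yloxy}dimethylsilane (racemic) | CCOC(OCC)c1ccccc1C(O[Si](C)(C)C(C)(C)C)C#C | intermediate
7 | 3-methylbut-2-enal | CC(C)=CC=O | starting material
8 | {3-[tert-butyl(dimethyl)silyloxy]-3-[2-(diethoxymethyl)phenyl]prop-1-yn-1-yl}lithium (not isolated) | CCOC(OCC)c1ccccc1C(O[Si](C)(C)C(C)(C)C)C#C[Li] | intermediate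
9 | 1-[tert-butyl(dimethyl)silyloxy]-1-[2-(diethoxymethyl)phenyl]-6-methylhept-5-en-2-yn-4-ol (racemic, both diastereomers) | CCOC(OCC)c1ccccc1C(O[Si](C)(C)C(C)(C)C)C#CC(O)C=C(C)C | intermediate
10 | 2-{1-[tert-butyl(dimethyl)silyloxy]-4-hydroxy-6-methylhept-5-en-2-yn-1-yl}benzaldehyde (racemic, both diastereomers) | O=Cc1ccccc1C(O[Si](C)(C)C(C)(C)C)C#CC(O)C=C(C)C | intermediate
11 | 2-(methoxycarbonyl)benzoic acid (monomethyl phthalate) | COC(=O)c1ccccc1C(=O)O | starting material
12 | methyl 2-(chlorocarbonyl)benzoate (not isolated) | COC(=O)c1ccccc1C(=O)Cl | intermediate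
13 | methyl 2-(2-diazoacetyl)benzoate | COC(=O)c1ccccc1C(=O)C=[N+]=[N-] | intermediate
14 | methyl 2-[3-(2-{1-[tert-butyl(dimethyl)silyloxy]-4-hydroxy-6-methylhept-5-en-2-yn-1-yl}phenyl)-2-diazo-3-hydroxypropanoyl]benzoate (racemic, all diastereomers) | COC(=O)c1ccccc1C(=O)C(=[N+]=[N-])C(O)c1ccccc1C(O[Si](C)(C)C(C)(C)C)C#CC(O)C=C(C)C | intermediate
15 | methyl 2-[3-(2-{1-[tert-butyl(dimethyl)silyloxy]-6-methyl-4-oxohept-5-en-2-yn-1-yl}phenyl)-2-diazo-3-oxopropanoyl]benzoate (racemic) | COC(=O)c1ccccc1C(=O)C(=[N+]=[N-])C(=O)c1ccccc1C(O[Si](C)(C)C(C)(C)C)C#CC(=O)C=C(C)C | intermediate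
16 | 3-(2-{1-[tert-butyl(dimethyl)silyloxy]-6-methyl-4-oxohept-5-en-2-yn-1-yl}benzoyl)-1-methoxy-2-benzopyrylium-4-olate (carbonyl ylide, not isolated) | COc1[o+]c(C(=O)c2ccccc2C(O[Si](C)(C)C(C)(C)C)C#CC(=O)C=C(C)C)c([O-])c2ccccc12 | intermediate
17 | oxygen-bridged cycloadduct: 3,4-benzo-fused 8-oxabicyclo[3.2.1]oct-6-en-2-one in which bridgehead C1 (former diazo carbon) carries the ring-B aryl ketone, bridgehead C5 carries OMe, C6 carries the 3-methylbut-2-enoyl group and C7 is tied back to the ring-B ketone through CH(OTBS) and an ortho-phenylene; racemic, one enantiomer drawn, bridge necessarily cis, both epimers at CH(OTBS) | CO[C@]12O[C@@]3(C(=O)c4ccccc41)C(=O)c1ccccc1C(O[Si](C)(C)C(C)(C)C)C3=C2C(=O)C=C(C)C | intermediate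
18 | methyl hemiketal formed on cleavage of the bridge C–O bond (the seven-membered ring carries C(OH)(OMe) where the tropone carbonyl will be; not isolated) | CC(C)=CC(=O)C1=C2C(O[Si](C)(C)C(C)(C)C)c3ccccc3C(=O)C2=C(O)c2ccccc2C1(O)OC | intermediate
19 | silyl-protected hydroxybenzotropone: the seven-membered ring holds in order the tropone C=O, the alkene carbon bearing the 3-methylbut-2-enoyl group, the alkene carbon bonded to CH(OTBS) of ring B, the ring-fusion carbon, the enol C–OH and the fused benzene; ring B = CH(OTBS)–ortho-phenylene–C(=O); racemic | CC(C)=CC(=O)C1=C2C(O[Si](C)(C)C(C)(C)C)c3ccccc3C(=O)C2=C(O)c2ccccc2C1=O | intermediate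
20 | free benzylic alcohol of 19 (not isolated) | CC(C)=CC(=O)C1=C2C(O)c3ccccc3C(=O)C2=C(O)c2ccccc2C1=O | intermediate
21 | cyclic hemiketal (2-hydroxy-2,5-dihydrofuran) from addition of the alcohol of 20 to the enoyl carbonyl (not isolated) | CC(C)=CC1(O)OC2c3ccccc3C(=O)C3=C(O)c4ccccc4C(=O)C1=C23 | intermediate
22 | radermachol (achiral) | CC(C)=Cc1oc2c3c(c(O)c4ccccc4c(=O)c13)C(=O)c1ccccc1-2 | target

Total step count: 11. Longest linear sequence: 10 steps (steps 1–5 and 7–11, from 1); step 6 is a one-step side branch.

Steps most likely to fail

Step 9. The diazo group may add thermally across the activated ynone, the carbenoid may be consumed by the triple bond or by the silyl ether oxygen before the ester oxygen closes the ylide, or the ylide may add only sluggishly through the aroyl tether. The fallback sets out from 10 and returns at 17; it carries the alkyne through the cycloaddition as an unactivated propargylic silyl ether and installs the enoyl carbonyl afterwards. Silylation of 10 (TESCl, imidazole, CH2Cl2) should give the triethylsilyl ether F1. DBU-catalysed addition of 13 then gives the diazo alcohol F2, and IBX in DMSO the diazo diketone F3, whose triple bond is no longer a partner for the diazo group. Rh2(OAc)4 in hot benzene should give the cycloadduct F4 by the known trapping of carbonyl ylides by unactivated tethered alkynes. PPTS in MeOH removes only the triethylsilyl group to give the allylic alcohol F5, and MnO2 in CH2Cl2 oxidizes it to 17.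

Step 7. The deprotonated diazoketone may close onto its own ortho ester (Dieckmann-type loss of material), or the addition equilibrium may lie on the side of the hindered aldehyde. The fallback sets out from 10 and 13 and returns at 15; it replaces the base-mediated addition by a base-free Roskamp coupling. SnCl2 (cat.) in CH2Cl2 at rt should join 10 and 13 with loss of N2 and a hydride shift to give the 1,3-diketone F6. Regitz diazo transfer (4-acetamidobenzenesulfonyl azide, Et3N, MeCN, 0 °C), carried out while the side chain is still an alcohol so that no Michael acceptor is present, gives the diazo diketone alcohol F7. IBX in DMSO then oxidizes the remaining alcohol to 15.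

Step 10. Electron transfer to the cross-conjugated dienone may compete with cleavage of the bridge C–O bond, leading to over-reduction or reductive coupling. The fallback sets out from 17 and returns at 22; it reverses the order of the endgame so that the dienone is gone before any reductant is used. Buffered desilylation of 17 (TBAF, AcOH, THF) gives the free alcohol F8. PPTS in warm toluene cyclodehydrates it to the furan-fused bridged ketal F9. Zn dust in AcOH (or SmI2 in THF/MeOH) then cleaves the bridge C–O bond beside the two ketones and, after loss of methanol and enolization, should give 22 directly.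

Further compounds
F1 | step 9 | 2-{1-[tert-butyl(dimethyl)silyloxy]-6-methyl-4-(triethylsilyloxy)hept-5-en-2-yn-1-yl}benzaldehyde | O=Cc1ccccc1C(O[Si](C)(C)C(C)(C)C)C#CC(O[Si](CC)(CC)CC)C=C(C)C
F2 | step 9 | methyl 2-[3-(2-{1-[tert-butyl(dimethyl)silyloxy]-6-methyl-4-(triethylsilyloxy)hept-5-en-2-yn-1-yl}phenyl)-2-diazo-3-hydroxypropanoyl]benzoate | COC(=O)c1ccccc1C(=O)C(=[N+]=[N-])C(O)c1ccccc1C(O[Si](C)(C)C(C)(C)C)C#CC(O[Si](CC)(CC)CC)C=C(C)C
F3 | step 9 | methyl 2-[3-(2-{1-[tert-butyl(dimethyl)silyloxy]-6-methyl-4-(triethylsilyloxy)hept-5-en-2-yn-1-yl}phenyl)-2-diazo-3-oxopropanoyl]benzoate | COC(=O)c1ccccc1C(=O)C(=[N+]=[N-])C(=O)c1ccccc1C(O[Si](C)(C)C(C)(C)C)C#CC(O[Si](CC)(CC)CC)C=C(C)C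
F4 | step 9 | oxygen-bridged cycloadduct bearing a 3-methyl-1-(triethylsilyloxy)but-2-enyl group in place of the enoyl group of 17 (racemic, bridge cis) | CO[C@]12O[C@@]3(C(=O)c4ccccc41)C(=O)c1ccccc1C(O[Si](C)(C)C(C)(C)C)C3=C2C(O[Si](CC)(CC)CC)C=C(C)C
F5 | step 9 | oxygen-bridged cycloadduct bearing a 1-hydroxy-3-methylbut-2-enyl group in place of the enoyl group of 17 (racemic, bridge cis) | CO[C@]12O[C@@]3(C(=O)c4ccccc41)C(=O)c1ccccc1C(O[Si](C)(C)C(C)(C)C)C3=C2C(O)C=C(C)C
F6 | step 7 | methyl 2-[3-(2-{1-[tert-butyl(dimethyl)silyloxy]-4-hydroxy-6-methylhept-5-en-2-yn-1-yl}phenyl)-3-oxopropanoyl]benzoate | COC(=O)c1ccccc1C(=O)CC(=O)c1ccccc1C(O[Si](C)(C)C(C)(C)C)C#CC(O)C=C(C)C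
F7 | step 7 | methyl 2-[3-(2-{1-[tert-butyl(dimethyl)silyloxy]-4-hydroxy-6-methylhept-5-en-2-yn-1-yl}phenyl)-2-diazo-3-oxopropanoyl]benzoate | COC(=O)c1ccccc1C(=O)C(=[N+]=[N-])C(=O)c1ccccc1C(O[Si](C)(C)C(C)(C)C)C#CC(O)C=C(C)C
F8 | step 10 | desilylated oxygen-bridged cycloadduct (free ring-B alcohol; racemic, bridge cis) | CO[C@]12O[C@@]3(C(=O)c4ccccc41)C(=O)c1ccccc1C(O)C3=C2C(=O)C=C(C)C
F9 | step 10 | furan-fused oxygen-bridged methyl ketal (furan carrying the 2-methylprop-1-enyl group already formed, bridge still intact; racemic) | CO[C@]12O[C@@]3(C(=O)c4ccccc41)C(=O)c1ccccc1-c1oc(C=C(C)C)c2c13
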